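## Retrosynthetic overview

1. The plan rests on ring B (C1' ether oxygen, C2' pentyl, C4' OH, C6' OH) being an olivetol ring. Its crowded C1' is traced back to the O–CH2 carbon of an acetoacetate hung on the C2 phenol oxygen of ring A (C1 CO2H, C2 O, C4 OMe, C6 pentanoyl), so the hindered diaryl ether C–O bond is made by an ordinary phenol alkylation.
2. Target ⇒ C3'-carboxylated resorcylate (hydrolysis, then loss of the olivetolic-type C3' carboxyl as CO2) ⇒ Diels–Alder benzannulation forming C1'–C2' and C3'–C4' from the 4-aryloxy-1-methoxy-1,3-bis(trimethylsilyloxy)butadiene and methyl oct-2-ynoate.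
3. Diene ⇒ 4-aryloxyacetoacetate ⇒ ring A phenol + methyl 4-chloroacetoacetate. The C1 acid and C6 ketone of ring A travel as one masked unit, the methyl pseudo-ester (3-butyl-3-methoxyphthalide): acid ketalisation of a 2-acylbenzoate drifts to this lactone anyway, no Lewis-acid-sensitive dioxolane is needed, and the lactone opens in base far faster than a doubly flanked methyl benzoate.
4. Ring A phenol ⇒ 2,4-dimethoxy-6-pentanoylbenzoic acid ⇒ 3-butyl-5,7-dimethoxyphthalide ⇒ amide-directed C6 lithiation of N,N-diethyl-2,4-dimethoxybenzamide and addition to pentanal.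
5. Ring order: ring A is bought, the auxiliary lactone ring is closed in step 2 and re-closed in step 5, ring B is closed in step 9, and the lactone is opened again in step 10.

Key step: step 9

Assumption: the target is handled as the open keto acid drawn in the SMILES. Its ring–chain tautomer (the 3-butyl-3-hydroxyphthalide lactol) is the same compound and needs no separate step.

Shorthand: ArA = (±)-3-butyl-3,5-dimethoxy-1-oxo-1,3-dihydroisobenzofuran-7-yl. Phthalide numbering is used: C1 is the lactone carbonyl, C3 is the ketal carbon bearing butyl and OMe, and C7 is next to the carbonyl-bearing ring carbon. ArA is therefore ring A with its C1 carboxyl and C6 pentanoyl group tied together as the methyl pseudo-ester. Primed locants belong to ring B.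

## Route

**Step 1**
Reactants: 1 2,4-dimethoxybenzoic acid
Product: 3 N,N-diethyl-2,4-dimethoxybenzamide, via 2,4-dimethoxybenzoyl chloride 2 (not isolated)
Conditions: SOCl2, DMF (cat.), toluene, 70 °C; concentrate; Et2NH (3 equiv), CH2Cl2, 0 °C → rt
Reagents that add atoms: thionyl chloride O=S(Cl)Cl (chlorine of 2 only); diethylamine CCNCC
Why: Acyl chloride formation and aminolysis (Schotten–Baumann-type amidation) are routine for electron-rich benzoic acids and install the tertiary amide that serves as directing group in step 2.

**Step 2**
Reactants: 3 N,N-diethyl-2,4-dimethoxybenzamide; 4 pentanal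
Product: 7 (±)-3-butyl-5,7-dimethoxyisobenzofuran-1(3H)-one, via aryllithium 5 (not isolated), via hydroxy amide 6 (not isolated)
Conditions: s-BuLi, TMEDA, THF, −78 °C; 4, −78 °C → rt; 6 M HCl, distil off THF, 90 °C
Reagents that add atoms: sec-butyllithium [Li]C(C)CC (lithium of 5 only)
Why: Directed ortho-metalation, in which the diethylamide outranks both methoxy groups and guides s-BuLi/TMEDA to C6 rather than to the position between the two methoxy groups, is followed by addition to the aldehyde and by acid lactonisation, where the new benzylic hydroxyl expels diethylamine (the standard release of such hindered amides); the carbinol carbon forms racemic and needs no control because step 3 oxidises it.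

**Step 3**
Reactants: 7 (±)-3-butyl-5,7-dimethoxyisobenzofuran-1(3H)-one
Product: 9 2,4-dimethoxy-6-pentanoylbenzoic acid, via sodium hydroxy carboxylate 8 (not isolated)
Conditions: NaOH, H2O–t-BuOH, 80 °C; KMnO4, 0 °C → rt; filter off MnO2; HCl to pH 2
Reagents that add atoms: sodium hydroxide [Na+].[OH-]
Why: Saponification holds the hydroxy acid open as its carboxylate, and alkaline permanganate oxidation of the secondary benzylic alcohol then gives the 2-acylbenzoic acid, a classical phthalide-to-keto-acid conversion in which the aryl methyl ethers are inert and unreacted material relactonises on acidification and stays behind in a bicarbonate extraction.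

**Step 4**
Reactants: 9 2,4-dimethoxy-6-pentanoylbenzoic acid
Product: 10 2-hydroxy-4-methoxy-6-pentanoylbenzoic acid
Conditions: BCl3 (3 equiv), CH2Cl2, −78 → 0 °C; 1 M HCl
Reagents that add atoms: none
Why: In this chelation-controlled aryl methyl ether cleavage BCl3 bridges the carboxyl carbonyl and the adjacent C2 methoxy oxygen in a six-membered chelate and chloride removes only that methyl group, whereas the C4 methoxy group has no carbonyl neighbour (the C6 ketone is flanked by C5–H only).

**Step 5**
Reactants: 10 2-hydroxy-4-methoxy-6-pentanoylbenzoic acid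
Product: 11 (±)-3-butyl-7-hydroxy-3,5-dimethoxyisobenzofuran-1(3H)-one (ArA–OH)
Conditions: MeOH, H2SO4 (cat.), 3 Å MS, 40 °C; solid NaHCO3
Reagents that add atoms: methanol CO
Why: In this acid-catalysed pseudo-esterification the keto acid sits in ring–chain equilibrium with its lactol, normal Fischer esterification is blocked by the two ortho substituents, and methanol is therefore taken up at the lactol carbon to give the cyclic ketal-lactone, whose new quaternary centre is racemic and is erased in step 10.

**Step 6**
Reactants: 11 ArA–OH; 12 methyl 4-chloroacetoacetate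
Product: 13 methyl 4-(ArA-oxy)-3-oxobutanoate
Conditions: NaH (2.2 equiv), THF–DMF, 0 °C; 12, NaI (cat.), 0 → 45 °C; AcOH quench
Reagents that add atoms: none
Why: In this Williamson ether synthesis one equivalent of NaH makes the phenoxide and the second parks the chloro keto ester as its enolate, which suppresses self-condensation while the primary chloride stays open to SN2 displacement, the usual access to 4-alkoxy- and 4-aryloxyacetoacetates.

**Step 7**
Reactants: 13 methyl 4-(ArA-oxy)-3-oxobutanoate
Product: 14 methyl 4-(ArA-oxy)-3-(trimethylsilyloxy)but-2-enoate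
Conditions: TMSCl, Et3N, toluene, rt, 48 h; filter under Ar, concentrate
Reagents that add atoms: chlorotrimethylsilane C[Si](C)(C)Cl
Why: Soft enolisation and O-silylation of a β-keto ester with Et3N/TMSCl gives the ester-conjugated silyl enol ether (C2=C3 of the butenoate, mixture of geometries without consequence), the usual first stage towards 1,3-bis(silyloxy)dienes, and the conditions leave the lactone ketal alone.

**Step 8**
Reactants: 14 methyl 4-(ArA-oxy)-3-(trimethylsilyloxy)but-2-enoate
Product: 16 (±)-3-butyl-3,5-dimethoxy-7-{[(1Z)-4-methoxy-2,4-bis(trimethylsilyloxy)buta-1,3-dien-1-yl]oxy}isobenzofuran-1(3H)-one, via lithium dienolate 15 (not isolated)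
Conditions: LDA (commercial solution, 1.3 equiv), THF, −78 °C; TMSCl, −78 °C → rt; concentrate, hexane, filter under Ar; used crude
Reagents that add atoms: lithium diisopropylamide CC(C)N([Li])C(C)C (lithium of 15 only); chlorotrimethylsilane C[Si](C)(C)Cl
Why: Kinetic γ-deprotonation of the β-silyloxy enoate at its O–CH2 group gives the extended lithium dienolate, which TMSCl traps on the ester oxygen (the usual second stage of bis-silyl dienol ether synthesis); at −78 °C the lactone, which has no α-hydrogen, should stay untouched, and the aryloxy group should settle trans to the diene chain (Z enol ether) to escape allylic strain.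

**Step 9**
Reactants: 16 bis-silyloxy diene; 17 methyl oct-2-ynoate
Product: 20 methyl 3-(ArA-oxy)-4,6-dihydroxy-2-pentylbenzoate, via cyclohexadiene adduct 18 (not isolated), via bis-silyl arene 19 (not isolated)
Conditions: 17 (neat, 8 equiv), sealed tube, Ar, 140 °C; remove excess 17 in vacuo; MeOH, PPTS (cat.), rt
Reagents that add atoms: none
Why: The donor-laden diene 16 (two oxygens on C4', one on C6', plus the aryloxy group) and the acceptor alkyne 17 should combine in a normal-electron-demand, highly asynchronous Diels–Alder reaction in which C1'–C2' bonding runs ahead of C3'–C4', the closest known reaction type being the thermal benzannulation of 1-alkoxy-1,3-bis(silyloxy)buta-1,3-dienes with alk-2-ynoates to 6-alkyl-2,4-dihydroxybenzoates. Ring B is closed in this single intermolecular [4+2] event as the cyclohexa-1,4-diene 18, whose C4' methoxy group and doubly allylic C1'–H then leave as methanol to give arene 19, and acid-catalysed methanolysis strips both silyl groups without harming the methyl pseudo-ester because exchange with methanol there is degenerate. The sp3 centres C1' and C4' of 18 arise without control and need none, since both are flattened on aromatisation, and the racemic ketal carbon of the lactone is a bystander that is erased in step 10. The step needs regioselectivity: the two ketene acetal oxygens and the C6' silyloxy group all make C1' the nucleophilic end of the diene and outweigh the weaker opposing push of the acyl-substituted aryloxy group, so C1' should meet the electrophilic pentyl-bearing β-carbon of 17 and C4' the ester-bearing α-carbon. Reactivity is helped by the Z enol ether, which points the aryloxy group away from the s-cis diene cavity, by the flat tied-back lactone, which is slimmer beside the ether oxygen than a twisted methyl ester, and by using cheap 17 as the solvent.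

**Step 10**
Reactants: 20 methyl 3-(ArA-oxy)-4,6-dihydroxy-2-pentylbenzoate
Product: 22 2-(2,4-dihydroxy-6-pentylphenoxy)-4-methoxy-6-pentanoylbenzoic acid, via diacid 21 (not isolated)
Conditions: KOH (2 M aq)–dioxane, reflux, Ar; cool, HCl to pH 3; 90 °C until gas evolution stops
Reagents that add atoms: potassium hydroxide [K+].[OH-]
Why: Hydroxide opens the pseudo-ester lactone (the resulting hemiketal expels methoxide and frees ketone and carboxylate) and saponifies the ring B ester, and after acidification the 2,4-dihydroxy-6-alkylbenzoic acid loses CO2 by ipso-protonation through its keto tautomer (thermal decarboxylation of a β-resorcylic acid), while the ring A acid, which has no free ortho or para hydroxyl and carries an acyl group, keeps its carboxyl.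

## Compound list

| No. | Name | SMILES | Role |
|---|---|---|---|
| 1 | 2,4-dimethoxybenzoic acid | COc1ccc(C(=O)O)c(OC)c1 | starting material |
| 2 | 2,4-dimethoxybenzoyl chloride | COc1ccc(C(=O)Cl)c(OC)c1 | intermediate |
| 3 | N,N-diethyl-2,4-dimethoxybenzamide | CCN(CC)C(=O)c1ccc(OC)cc1OC | intermediate |
| 4 | pentanal | CCCCC=O | starting material |
| 5 | N,N-diethyl-2-lithio-4,6-dimethoxybenzamide | [Li]c1cc(OC)cc(OC)c1C(=O)N(CC)CC | intermediate |
| 6 | (±)-N,N-diethyl-2-(1-hydroxypentyl)-4,6-dimethoxybenzamide | CCCCC(O)c1cc(OC)cc(OC)c1C(=O)N(CC)CC | intermediate |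
| 7 | (±)-3-butyl-5,7-dimethoxyisobenzofuran-1(3H)-one | CCCCC1OC(=O)c2c(OC)cc(OC)cc21 | intermediate |
| 8 | sodium (±)-2-(1-hydroxypentyl)-4,6-dimethoxybenzoate | CCCCC(O)c1cc(OC)cc(OC)c1C(=O)[O-].[Na+] | intermediate |
| 9 | 2,4-dimethoxy-6-pentanoylbenzoic acid | CCCCC(=O)c1cc(OC)cc(OC)c1C(=O)O | intermediate |
| 10 | 2-hydroxy-4-methoxy-6-pentanoylbenzoic acid | CCCCC(=O)c1cc(OC)cc(O)c1C(=O)O | intermediate |
| 11 | (±)-3-butyl-7-hydroxy-3,5-dimethoxyisobenzofuran-1(3H)-one | CCCCC1(OC)OC(=O)c2c(O)cc(OC)cc21 | intermediate |
| 12 | methyl 4-chloroacetoacetate | COC(=O)CC(=O)CCl | starting material |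
| 13 | (±)-methyl 4-[(3-butyl-3,5-dimethoxy-1-oxo-1,3-dihydroisobenzofuran-7-yl)oxy]-3-oxobutanoate | CCCCC1(OC)OC(=O)c2c(OCC(=O)CC(=O)OC)cc(OC)cc21 | intermediate |
| 14 | (±)-methyl 4-[(3-butyl-3,5-dimethoxy-1-oxo-1,3-dihydroisobenzofuran-7-yl)oxy]-3-(trimethylsilyloxy)but-2-enoate (E/Z mixture) | CCCCC1(OC)OC(=O)c2c(OCC(O[Si](C)(C)C)=CC(=O)OC)cc(OC)cc21 | intermediate |
| 15 | lithium dienolate of 14 (lithium on the ester oxygen, Z enol ether) | COC(O[Li])=C/C(O[Si](C)(C)C)=C/Oc1cc(OC)cc2c1C(=O)OC2(CCCC)OC | intermediate |
| 16 | (±)-3-butyl-3,5-dimethoxy-7-{[(1Z)-4-methoxy-2,4-bis(trimethylsilyloxy)buta-1,3-dien-1-yl]oxy}isobenzofuran-1(3H)-one (ketene acetal geometry immaterial) | COC(O[Si](C)(C)C)=C/C(O[Si](C)(C)C)=C/Oc1cc(OC)cc2c1C(=O)OC2(CCCC)OC | intermediate |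
| 17 | methyl oct-2-ynoate | CCCCCC#CC(=O)OC | starting material |
| 18 | methyl 3-(ArA-oxy)-6-methoxy-2-pentyl-4,6-bis(trimethylsilyloxy)cyclohexa-1,4-diene-1-carboxylate (mixture of diastereomers) | CCCCCC1=C(C(=O)OC)C(OC)(O[Si](C)(C)C)C=C(O[Si](C)(C)C)C1Oc1cc(OC)cc2c1C(=O)OC2(CCCC)OC | intermediate |
| 19 | (±)-methyl 3-(ArA-oxy)-2-pentyl-4,6-bis(trimethylsilyloxy)benzoate | CCCCCc1c(C(=O)OC)c(O[Si](C)(C)C)cc(O[Si](C)(C)C)c1Oc1cc(OC)cc2c1C(=O)OC2(CCCC)OC | intermediate |
| 20 | (±)-methyl 3-[(3-butyl-3,5-dimethoxy-1-oxo-1,3-dihydroisobenzofuran-7-yl)oxy]-4,6-dihydroxy-2-pentylbenzoate | CCCCCc1c(C(=O)OC)c(O)cc(O)c1Oc1cc(OC)cc2c1C(=O)OC2(CCCC)OC | intermediate |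
| 21 | 3-(2-carboxy-5-methoxy-3-pentanoylphenoxy)-4,6-dihydroxy-2-pentylbenzoic acid | CCCCCc1c(C(=O)O)c(O)cc(O)c1Oc1cc(OC)cc(C(=O)CCCC)c1C(=O)O | intermediate |
| 22 | 2-(2,4-dihydroxy-6-pentylphenoxy)-4-methoxy-6-pentanoylbenzoic acid (no stereocentre) | CCCCCc1cc(O)cc(O)c1Oc1cc(OC)cc(C(=O)CCCC)c1C(=O)O | target |

Total step count: 10.
Longest linear sequence: 10 steps (1 → 22); 4, 12 and 17 are bought and enter directly.

## Steps most likely to fail

**1. Step 9.** Both carbons that must join first (C1' of the diene and the β-carbon of the ynoate) are substituted. Three things may go wrong: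
- The cycloaddition may be slower than thermal decay of the diene (silyl migration, or protodesilylation back to the keto ester).
- The reaction may halt after the first bond as an open-chain Michael adduct.
- The C4' ketal may shed silanol in place of methanol.

The fallback sets out from 16 and comes back to the route at 19. The alkyne is replaced by methyl octa-2,3-dienoate F1, made from hexanoyl chloride, Ph3P=CHCO2Me and Et3N (Wittig-type allenoate synthesis). Its sp-hybridised central carbon is less shielded and its conjugated C2=C3 bond is a markedly better dienophile for 1,3-bis(silyloxy)dienes. Warming in toluene at 60–80 °C should therefore give the pentylidene cyclohexene adduct F2 with the same regiochemistry. β-Elimination of methanol (C3'–H, C4'–OMe) and a prototropic shift of C1'–H to the exocyclic carbon, which turns pentylidene into pentyl, then lead to 19. Methanolysis as in step 9 gives 20.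

**2. Step 8.** The carbon end of the lithium dienolate may attack the neighbouring lactone carbonyl (Dieckmann-type closure to a benzofuranone). Silylation may also occur on carbon, or the enol ether geometry may be poorly controlled.

The fallback sets out from 13 and comes back at 16. The keto ester is bis-silylated in one operation by electrophile-assisted soft enolisation with TMSOTf (2.3 equiv) and Et3N in Et2O at 0 °C. No metal dienolate is ever present, and step 7 falls away. The lactone ketal should resist ionisation because its cation would sit ortho to the lactone acyl group and meta to both ring oxygens. This fallback makes no new compound (F0).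

**3. Step 6.** Base-induced self-condensation or cyclisation of the chloro keto ester may outrun displacement, because the hydrogen-bonded phenoxide is a weak nucleophile. Alkylation on carbon may also compete.

The fallback sets out from 11 and comes back at 13.
- O-Alkylation with benzyl bromoacetate (K2CO3, acetone, reflux) gives benzyl (ArA-oxy)acetate F3.
- Hydrogenolysis (H2, Pd/C, EtOAc) gives (ArA-oxy)acetic acid F4.
- 1,1'-Carbonyldiimidazole in THF gives the acyl imidazole F5.
- Treatment with preformed Mg(O2CCH2CO2Me)2 (Masamune–Brooks homologation, decarboxylative Claisen condensation under neutral conditions) delivers 13.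

## Further compounds

F1 | step 9 | methyl octa-2,3-dienoate (racemic) | CCCCC=C=CC(=O)OC
F2 | step 9 | methyl 3-(ArA-oxy)-6-methoxy-2-pentylidene-4,6-bis(trimethylsilyloxy)cyclohex-4-ene-1-carboxylate (mixture of isomers) | CCCCC=C1C(C(=O)OC)C(OC)(O[Si](C)(C)C)C=C(O[Si](C)(C)C)C1Oc1cc(OC)cc2c1C(=O)OC2(CCCC)OC
F0 | step 8 | none | none
F3 | step 6 | (±)-benzyl 2-[(3-butyl-3,5-dimethoxy-1-oxo-1,3-dihydroisobenzofuran-7-yl)oxy]acetate | CCCCC1(OC)OC(=O)c2c(OCC(=O)OCc3ccccc3)cc(OC)cc21
F4 | step 6 | (±)-2-[(3-butyl-3,5-dimethoxy-1-oxo-1,3-dihydroisobenzofuran-7-yl)oxy]acetic acid | CCCCC1(OC)OC(=O)c2c(OCC(=O)O)cc(OC)cc21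
F5 | step 6 | (±)-3-butyl-7-[2-(imidazol-1-yl)-2-oxoethoxy]-3,5-dimethoxyisobenzofuran-1(3H)-one | CCCCC1(OC)OC(=O)c2c(OCC(=O)n3ccnc3)cc(OC)cc21
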